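**Plan**

1. Germacrane numbering is used: C1 ketone, C2=C3, C4=C5 (C15 methyl on C4), C6 (lactone O), C7, C8 (ester O), C9, C10 (C14 methyl, ether O to C3), C11=C13, C12 lactone carbonyl. Retrosynthetic cuts, in order: O6–C12 together with C5–C6 (alkenyl iodide at C5, aldehyde at C6, methyl ester at C12); the C8 ester; C7–C8 (aldehyde plus a γ-substituted 2-(bromomethyl)acrylate); C1–C2 and O–C3 of the furanone.
2. Forward: the 3(2H)-furanone ring (O, C3, C2, C1, C10) is built first from (R)-citramalic acid and a Z-iodoenone; an indium Barbier allylation brings in C6, C7 and C11–C13; O8 is esterified; the last step closes the carbocycle at C5–C6 and, in the same flask, the γ-lactone.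
3. Feature that makes the closure possible: the planar furanone holds its two arms (C4 on C3, C9 on C10) as a rigid bend, so only nine atoms, four of them fixed in the furanone, lie in the ring being closed. The Z C4=C5 bond turns C5 toward C6, and C12 sits γ to the new C6 oxygen, so the lactone follows at once.
4. Stereochemistry: C10 from (R)-citramalic acid; C2′ from (S)-2-methylbutanoic anhydride; Z C4=C5 from anti carbomagnesiation of a propargylic alcohol; C7/C8 syn from the chair transition state of a Z-allylindium, with the face relative to C10 secured by separation; C6 in the ring closure under control of C7.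

Key step: step 13

Assumption: compounds 1, 5, 12, 13 (as its aqueous solution) and 17 are taken as commercial.

**Step 1**
Reactants: 1 (R)-citramalic acid
Product: 2 2-[(4R)-2,2,4-trimethyl-5-oxo-1,3-dioxolan-4-yl]acetic acid
Conditions: Me2C(OMe)2, TsOH·H2O (cat.), CH2Cl2, rt
Reagents that add atoms: 2,2-dimethoxypropane, COC(C)(C)OC
Why: Acid-catalysed acetalisation closes the five-membered dioxolanone on the α-hydroxy acid unit in preference to the six-membered alternative, which sets the C8 carboxyl apart from the C1 carboxyl without touching the quaternary stereocentre.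

**Step 2**
Reactants: 2 2-[(4R)-2,2,4-trimethyl-5-oxo-1,3-dioxolan-4-yl]acetic acid
Product: 3 (5R)-5-(2-hydroxyethyl)-2,2,5-trimethyl-1,3-dioxolan-4-one
Conditions: BH3·SMe2, B(OMe)3, THF, 0 °C to rt
Reagents that add atoms: none
Why: Borane reduces the free carboxylic acid chemoselectively beside the ester-like dioxolanone, as established for the malic acid analogue, and no stereocentre is involved.

**Step 3**
Reactants: 3 (5R)-5-(2-hydroxyethyl)-2,2,5-trimethyl-1,3-dioxolan-4-one
Product: 4 (5R)-5-[2-(tert-butyldimethylsilyloxy)ethyl]-2,2,5-trimethyl-1,3-dioxolan-4-one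
Conditions: TBSCl, imidazole, CH2Cl2, 0 °C to rt
Reagents that add atoms: tert-butyldimethylsilyl chloride, CC(C)(C)[Si](C)(C)Cl
Why: Standard silylation of the primary alcohol stops its translactonisation onto the dioxolanone and masks O8 for the enolate chemistry of step 6.

**Step 4**
Reactants: 5 but-3-yn-2-ol (racemic)
Product: 6 (Z)-4-iodo-3-methylbut-3-en-2-ol (racemic)
Conditions: MeMgBr (3 equiv), CuI (0.2 equiv), THF, −10 °C to rt; then I2, THF, −78 to 0 °C
Reagents that add atoms: methylmagnesium bromide, C[Mg]Br; iodine, II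
Why: Copper-catalysed carbomagnesiation of a propargylic alcohol adds methyl and magnesium anti across the alkyne through a five-membered alkenylmagnesium alkoxide chelate, and iodinolysis with retention places iodine cis to the carbinol carbon, which is the Z geometry needed at C4=C5.

**Step 5**
Reactants: 6 (Z)-4-iodo-3-methylbut-3-en-2-ol
Product: 7 (Z)-4-iodo-3-methylbut-3-en-2-one
Conditions: Dess–Martin periodinane, NaHCO3, CH2Cl2, 0 °C to rt
Reagents that add atoms: none
Why: Neutral Dess–Martin oxidation of the secondary allylic alcohol gives the enone without isomerising the iodoalkene and removes the racemic carbinol centre.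

**Step 6**
Reactants: 4 (5R)-5-[2-(tert-butyldimethylsilyloxy)ethyl]-2,2,5-trimethyl-1,3-dioxolan-4-one; 7 (Z)-4-iodo-3-methylbut-3-en-2-one
Product: 10 (2R)-2-(2-hydroxyethyl)-5-[(Z)-1-iodoprop-1-en-2-yl]-2-methylfuran-3(2H)-one, via hydroxy diketone 8 (not isolated), via furanone silyl ether 9 (not isolated)
Conditions: LiN(SiMe3)2 (2.3 equiv), 7 (2.2 equiv), THF, −78 °C; 4, −78 to −40 °C; then 1 M aq. H2SO4, THF, rt
Reagents that add atoms: none
Why: Crossed Claisen acylation of the kinetic methyl-side lithium enolate of 7 by the non-enolisable dioxolanone 4 (the acylation used in tetronic acid synthesis) releases acetone and gives the α′-hydroxy-1,3-diketone 8, whose lithium chelate keeps the enolate oxygen away from the iodoalkene; non-nucleophilic aqueous acid then effects the classical 5-exo cyclodehydration to the 3(2H)-furanone and cleaves the silyl ether, with the quaternary C10 carried through unchanged.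

**Step 7**
Reactants: 10 (2R)-2-(2-hydroxyethyl)-5-[(Z)-1-iodoprop-1-en-2-yl]-2-methylfuran-3(2H)-one
Product: 11 2-[(2R)-5-[(Z)-1-iodoprop-1-en-2-yl]-2-methyl-3-oxo-2,3-dihydrofuran-2-yl]acetaldehyde
Conditions: Dess–Martin periodinane, NaHCO3, CH2Cl2, 0 °C; used crude
Reagents that add atoms: none
Why: Buffered Dess–Martin oxidation avoids amine bases, because the aldehyde carries the vinylogous-ester oxygen of C10 in the β position and would open the furanone by β-elimination.

**Step 8**
Reactants: 12 methyl acrylate; 13 2,2-dimethoxyacetaldehyde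
Product: 14 methyl 3-hydroxy-4,4-dimethoxy-2-methylidenebutanoate (racemic)
Conditions: DABCO (0.5 equiv), 12 (excess), dioxane–H2O, rt
Reagents that add atoms: none
Why: Morita–Baylis–Hillman reaction of an electron-poor aldehyde with an acrylate; the carbinol centre is lost in step 9.

**Step 9**
Reactants: 14 methyl 3-hydroxy-4,4-dimethoxy-2-methylidenebutanoate
Product: 15 methyl (Z)-2-(bromomethyl)-4,4-dimethoxybut-2-enoate
Conditions: NBS, Me2S, CH2Cl2, 0 °C to rt
Reagents that add atoms: N-bromosuccinimide, O=C1CCC(=O)N1Br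
Why: Bromide attacks the alkoxysulfonium salt with allylic transposition (SN2′) and gives the favoured Z-2-(bromomethyl)alk-2-enoate, acetal cis to CH2Br, under conditions neutral enough for the acetal.

**Step 10**
Reactants: 11 2-[(2R)-5-[(Z)-1-iodoprop-1-en-2-yl]-2-methyl-3-oxo-2,3-dihydrofuran-2-yl]acetaldehyde; 15 methyl (Z)-2-(bromomethyl)-4,4-dimethoxybut-2-enoate
Product: 16 methyl (3R,4R)-3-(dimethoxymethyl)-4-hydroxy-5-[(2R)-5-[(Z)-1-iodoprop-1-en-2-yl]-2-methyl-3-oxo-2,3-dihydrofuran-2-yl]-2-methylidenepentanoate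
Conditions: indium powder (1.5 equiv), 15 (1.5 equiv), THF–H2O (1:1), rt
Reagents that add atoms: none
Why: Indium-mediated Barbier 2-(alkoxycarbonyl)allylation, in which the allylindium reacts at its γ-carbon through a chair transition state with the acetal group (cis to CH2In) axial and so gives the syn C7/C8 pair, while the remote quaternary C10 is expected to bias the aldehyde face only weakly, so the (7R,8R) isomer 16 is to be separated from its (7S,8S) partner by chromatography; iodoalkene, furanone and acetal are inert to indium metal.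

**Step 11**
Reactants: 16 (the hydroxy ester of step 10); 17 (2S)-2-methylbutanoic anhydride
Product: 18 methyl (3R,4R)-3-(dimethoxymethyl)-5-[(2R)-5-[(Z)-1-iodoprop-1-en-2-yl]-2-methyl-3-oxo-2,3-dihydrofuran-2-yl]-2-methylidene-4-[(2S)-2-methylbutanoyloxy]pentanoate
Conditions: 17 (2 equiv), DMAP (0.2 equiv), pyridine, CH2Cl2, 0 °C to rt
Reagents that add atoms: none
Why: DMAP-catalysed acylation with the symmetrical anhydride avoids a ketene pathway and so keeps the 2′S centre, and it is run at once because the free γ-hydroxy ester could lactonise onto C12.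

**Step 12**
Reactants: 18 (the acetal ester of step 11)
Product: 19 methyl (3R,4R)-3-formyl-5-[(2R)-5-[(Z)-1-iodoprop-1-en-2-yl]-2-methyl-3-oxo-2,3-dihydrofuran-2-yl]-2-methylidene-4-[(2S)-2-methylbutanoyloxy]pentanoate
Conditions: CF3CO2H–H2O (9:1), CHCl3, 0 °C, short contact; used directly
Reagents that add atoms: water, O
Why: Acid-catalysed hydrolysis of the dimethyl acetal at low temperature is chosen over any basic unmasking because H7 is α to the aldehyde and allylic to the acrylate.

**Step 13**
Reactants: 19 (the iodoalkene aldehyde of step 12)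
Product: 21 (4Z,6R,7R,8R,10R)-8-[(2S)-2-methylbutanoyloxy]-1-oxo-3,10-epoxygermacra-2,4,11(13)-trien-12,6-olide (CNP0174601.1), via seco hydroxy ester 20 (not isolated)
Conditions: CrCl2 (10 equiv), NiCl2 (0.1 equiv), degassed DMSO–THF, 0.003 M, slow addition of 19, rt; aq. NH4Cl work-up
Reagents that add atoms: none
Why: Zerovalent nickel (formed in the flask from NiCl2 and CrCl2) inserts into the C5–I bond with retention of the Z geometry and hands the alkenyl group to chromium, the trivalent alkenylchromium adds to the C6 aldehyde, and the chromium alkoxide of 20 then attacks the C12 methyl ester and expels methoxide. The closest known reaction type is the intramolecular Nozaki–Hiyama–Kishi macrocyclisation, joined to the in-flask lactonisation known for chromium γ-alkoxides of 2-alkylidene esters. The medium ring (nine-membered through the furanone oxygen, ten-membered all-carbon) closes exo-trig at the aldehyde carbon and the lactone closes 5-exo-trig at C12. The new stereocentre C6 is controlled by C7 inside the cyclic transition state: with the acrylate arm on C7 turned away from the incoming C5, the chromium-bound carbonyl oxygen should lie next to the small H7 and not next to C8 with its acyloxy group, which gives the 6R alkoxide (H6 anti to H7), the only one that closes a trans-fused lactone. The step needs addition to the aldehyde alone and ring closure over oligomerisation; alkenylchromium reagents leave the esters, the furanone carbonyl and the acrylate untouched, and the furanone bend, the Z alkene and high dilution favour the intramolecular path. The medium is not basic, so H7 should stay in place.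

**Compound list**

1 | (R)-citramalic acid, (2R)-2-hydroxy-2-methylbutanedioic acid | OC(=O)[C@@](C)(CC(=O)O)O | starting material
2 | 2-[(4R)-2,2,4-trimethyl-5-oxo-1,3-dioxolan-4-yl]acetic acid | O=C1OC(C)(C)O[C@]1(C)CC(=O)O | intermediate
3 | (5R)-5-(2-hydroxyethyl)-2,2,5-trimethyl-1,3-dioxolan-4-one | O=C1OC(C)(C)O[C@]1(C)CCO | intermediate
4 | (5R)-5-[2-(tert-butyldimethylsilyloxy)ethyl]-2,2,5-trimethyl-1,3-dioxolan-4-one | O=C1OC(C)(C)O[C@]1(C)CCO[Si](C)(C)C(C)(C)C | intermediate
5 | but-3-yn-2-ol (racemic) | CC(O)C#C | starting material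
6 | (Z)-4-iodo-3-methylbut-3-en-2-ol (racemic) | I/C=C(/C)C(C)O | intermediate
7 | (Z)-4-iodo-3-methylbut-3-en-2-one | I/C=C(/C)C(C)=O | intermediate
8 | (1Z,6R)-8-(tert-butyldimethylsilyloxy)-6-hydroxy-1-iodo-2,6-dimethyloct-1-ene-3,5-dione | I/C=C(/C)C(=O)CC(=O)[C@@](C)(CCO[Si](C)(C)C(C)(C)C)O | intermediate
9 | (2R)-2-[2-(tert-butyldimethylsilyloxy)ethyl]-5-[(Z)-1-iodoprop-1-en-2-yl]-2-methylfuran-3(2H)-one | I/C=C(/C)C1=CC(=O)[C@@](C)(CCO[Si](C)(C)C(C)(C)C)O1 | intermediate
10 | (2R)-2-(2-hydroxyethyl)-5-[(Z)-1-iodoprop-1-en-2-yl]-2-methylfuran-3(2H)-one | I/C=C(/C)C1=CC(=O)[C@@](C)(CCO)O1 | intermediate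
11 | 2-[(2R)-5-[(Z)-1-iodoprop-1-en-2-yl]-2-methyl-3-oxo-2,3-dihydrofuran-2-yl]acetaldehyde | I/C=C(/C)C1=CC(=O)[C@@](C)(CC=O)O1 | intermediate
12 | methyl acrylate | C=CC(=O)OC | starting material
13 | 2,2-dimethoxyacetaldehyde | COC(OC)C=O | starting material
14 | methyl 3-hydroxy-4,4-dimethoxy-2-methylidenebutanoate (racemic) | C=C(C(=O)OC)C(O)C(OC)OC | intermediate
15 | methyl (Z)-2-(bromomethyl)-4,4-dimethoxybut-2-enoate | BrC/C(=C\C(OC)OC)C(=O)OC | intermediate
16 | methyl (3R,4R)-3-(dimethoxymethyl)-4-hydroxy-5-[(2R)-5-[(Z)-1-iodoprop-1-en-2-yl]-2-methyl-3-oxo-2,3-dihydrofuran-2-yl]-2-methylidenepentanoate | I/C=C(/C)C1=CC(=O)[C@@](C)(C[C@@H](O)[C@@H](C(=C)C(=O)OC)C(OC)OC)O1 | intermediate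
17 | (2S)-2-methylbutanoic anhydride | CC[C@H](C)C(=O)OC(=O)[C@@H](C)CC | starting material
18 | methyl (3R,4R)-3-(dimethoxymethyl)-5-[(2R)-5-[(Z)-1-iodoprop-1-en-2-yl]-2-methyl-3-oxo-2,3-dihydrofuran-2-yl]-2-methylidene-4-[(2S)-2-methylbutanoyloxy]pentanoate | I/C=C(/C)C1=CC(=O)[C@@](C)(C[C@@H](OC(=O)[C@@H](C)CC)[C@@H](C(=C)C(=O)OC)C(OC)OC)O1 | intermediate
19 | methyl (3R,4R)-3-formyl-5-[(2R)-5-[(Z)-1-iodoprop-1-en-2-yl]-2-methyl-3-oxo-2,3-dihydrofuran-2-yl]-2-methylidene-4-[(2S)-2-methylbutanoyloxy]pentanoate | I/C=C(/C)C1=CC(=O)[C@@](C)(C[C@@H](OC(=O)[C@@H](C)CC)[C@@H](C(=C)C(=O)OC)C=O)O1 | intermediate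
20 | methyl (4Z,6R,7S,8R,10R)-6-hydroxy-8-[(2S)-2-methylbutanoyloxy]-1-oxo-3,10-epoxygermacra-2,4,11(13)-trien-12-oate | O[C@@H]1/C=C(/C)C2=CC(=O)[C@@](C)(C[C@@H](OC(=O)[C@@H](C)CC)[C@H]1C(=C)C(=O)OC)O2 | intermediate
21 | (4Z,6R,7R,8R,10R)-8-[(2S)-2-methylbutanoyloxy]-1-oxo-3,10-epoxygermacra-2,4,11(13)-trien-12,6-olide (CNP0174601.1) | C=C1C(=O)O[C@@H]2/C=C(/C)C3=CC(=O)[C@@](C)(C[C@@H](OC(=O)[C@@H](C)CC)[C@@H]12)O3 | target

**Step count**

Total: 13 steps. Longest linear sequence: 9 steps (1, 2, 3, 6, 7, 10, 11, 12, 13).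

**Steps most likely to fail**

Step 13. The ring-closing addition may take the wrong face of the C6 aldehyde, or be overtaken by intermolecular coupling. The fallback sets out from 19 and moves the control of C6 from the ring closure to an inversion after it. It applies if the closure gives the 6-epimer in its open form, methyl (4Z,6S,7S,8R,10R)-6-hydroxy-8-[(2S)-2-methylbutanoyloxy]-1-oxo-3,10-epoxygermacra-2,4,11(13)-trien-12-oate F1; a 6-epimer that had already closed a cis lactone would not be rescued this way. Mitsunobu reaction of F1 with chloroacetic acid (PPh3, diisopropyl azodicarboxylate, THF, 0 °C) should give the inverted 6R chloroacetate, methyl (4Z,6R,7R,8R,10R)-6-(chloroacetoxy)-8-[(2S)-2-methylbutanoyloxy]-1-oxo-3,10-epoxygermacra-2,4,11(13)-trien-12-oate F2. Thiourea with NaHCO3 in EtOH removes the chloroacetyl group beside the other esters and returns the route at 20, which should lactonise to 21 on standing or with catalytic PPTS.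

Step 10. The aldehyde face may be chosen poorly, since C10 gives only weak 1,3-induction. The fallback sets out from 15 and 11 and uses reagent control. Palladium-catalysed borylation of 15 (B2pin2, Pd2(dba)3, toluene) should give the pinacol allylboronate with the same alkene geometry, methyl (E)-4,4-dimethoxy-2-[(4,4,5,5-tetramethyl-1,3,2-dioxaborolan-2-yl)methyl]but-2-enoate F3. Allylboration of 11 with F3 under catalysis by a chiral phosphoric acid, 3,3′-bis(2,4,6-triisopropylphenyl)-1,1′-binaphthyl-2,2′-diyl hydrogen phosphate, in toluene at low temperature should give the syn adduct through the closed transition state, with the face set by the catalyst. The enantiomer of the acid that matches would be chosen on a model aldehyde. The route is rejoined at 16.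

Step 12. Acid unmasking may epimerise C7 or move the C11=C13 double bond into conjugation with the aldehyde. The fallback sets out from 11 and 12 and carries C6 as a silyl ether, so that the aldehyde is made by neutral oxidation.
- Morita–Baylis–Hillman reaction of 12 with commercial (tert-butyldimethylsilyloxy)acetaldehyde should give methyl 4-(tert-butyldimethylsilyloxy)-3-hydroxy-2-methylidenebutanoate F4.
- NBS and Me2S convert it into methyl (Z)-2-(bromomethyl)-4-(tert-butyldimethylsilyloxy)but-2-enoate F5.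
- Indium-mediated addition of F5 to 11 should give methyl (3S,4R)-3-[(tert-butyldimethylsilyloxy)methyl]-4-hydroxy-5-[(2R)-5-[(Z)-1-iodoprop-1-en-2-yl]-2-methyl-3-oxo-2,3-dihydrofuran-2-yl]-2-methylidenepentanoate F6.
- Acylation with 17 and DMAP gives the corresponding 4-[(2S)-2-methylbutanoyloxy] ester F7.
- Buffered HF·pyridine in THF at 0 °C frees the primary alcohol, methyl (3S,4R)-3-(hydroxymethyl)-5-[(2R)-5-[(Z)-1-iodoprop-1-en-2-yl]-2-methyl-3-oxo-2,3-dihydrofuran-2-yl]-2-methylidene-4-[(2S)-2-methylbutanoyloxy]pentanoate F8.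
- F8 is oxidised at once with Dess–Martin periodinane and NaHCO3, before it can lactonise, and the route is rejoined at 19.

**Further compounds**

F1 | step 13 | methyl (4Z,6S,7S,8R,10R)-6-hydroxy-8-[(2S)-2-methylbutanoyloxy]-1-oxo-3,10-epoxygermacra-2,4,11(13)-trien-12-oate | O[C@H]1/C=C(/C)C2=CC(=O)[C@@](C)(C[C@@H](OC(=O)[C@@H](C)CC)[C@H]1C(=C)C(=O)OC)O2
F2 | step 13 | methyl (4Z,6R,7R,8R,10R)-6-(chloroacetoxy)-8-[(2S)-2-methylbutanoyloxy]-1-oxo-3,10-epoxygermacra-2,4,11(13)-trien-12-oate | ClCC(=O)O[C@@H]1/C=C(/C)C2=CC(=O)[C@@](C)(C[C@@H](OC(=O)[C@@H](C)CC)[C@H]1C(=C)C(=O)OC)O2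
F3 | step 10 | methyl (E)-4,4-dimethoxy-2-[(4,4,5,5-tetramethyl-1,3,2-dioxaborolan-2-yl)methyl]but-2-enoate | CC1(C)OB(C/C(=C\C(OC)OC)C(=O)OC)OC1(C)C
F4 | step 12 | methyl 4-(tert-butyldimethylsilyloxy)-3-hydroxy-2-methylidenebutanoate (racemic) | C=C(C(=O)OC)C(O)CO[Si](C)(C)C(C)(C)C
F5 | step 12 | methyl (Z)-2-(bromomethyl)-4-(tert-butyldimethylsilyloxy)but-2-enoate | BrC/C(=C\CO[Si](C)(C)C(C)(C)C)C(=O)OC
F6 | step 12 | methyl (3S,4R)-3-[(tert-butyldimethylsilyloxy)methyl]-4-hydroxy-5-[(2R)-5-[(Z)-1-iodoprop-1-en-2-yl]-2-methyl-3-oxo-2,3-dihydrofuran-2-yl]-2-methylidenepentanoate | I/C=C(/C)C1=CC(=O)[C@@](C)(C[C@@H](O)[C@@H](C(=C)C(=O)OC)CO[Si](C)(C)C(C)(C)C)O1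
F7 | step 12 | methyl (3S,4R)-3-[(tert-butyldimethylsilyloxy)methyl]-5-[(2R)-5-[(Z)-1-iodoprop-1-en-2-yl]-2-methyl-3-oxo-2,3-dihydrofuran-2-yl]-2-methylidene-4-[(2S)-2-methylbutanoyloxy]pentanoate | I/C=C(/C)C1=CC(=O)[C@@](C)(C[C@@H](OC(=O)[C@@H](C)CC)[C@@H](C(=C)C(=O)OC)CO[Si](C)(C)C(C)(C)C)O1
F8 | step 12 | methyl (3S,4R)-3-(hydroxymethyl)-5-[(2R)-5-[(Z)-1-iodoprop-1-en-2-yl]-2-methyl-3-oxo-2,3-dihydrofuran-2-yl]-2-methylidene-4-[(2S)-2-methylbutanoyloxy]pentanoate | I/C=C(/C)C1=CC(=O)[C@@](C)(C[C@@H](OC(=O)[C@@H](C)CC)[C@@H](C(=C)C(=O)OC)CO)O1
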